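**The problem**

Compound 14 is an unsymmetrical biflavone ether. Two 5-hydroxy-7-methoxyflavone units are joined by one oxygen that links C4' of the para-phenylene ring B of unit 1 (benzo ring A, pyranone ring C) to C8'' of benzo ring D of unit 2 (pyranone ring E, 4-hydroxyphenyl ring F). There is no stereocentre, so the difficulty is regiochemical. Ring D carries oxygen at C5'', C7'', C8'' and C8a''. A ring D ketone with oxygen on both carbons ortho to the acyl group can close ring E toward either one, which puts the aryloxy group at C8'' or at C6''. A correctly closed 5''-hydroxyflavone can still scramble the two in hot acid by ring opening and reclosure (Wessely–Moser rearrangement). Ring A has the same 5,7-pattern but is unsubstituted at C6 and C8 and poses no such question. The C2=C3 and C2''=C3'' bonds (reducible, opened by hot alkali), the electron-rich ether rings (oxidants, electrophiles) and the C7 and C7'' methyl ethers, which must stay distinct from three free hydroxyls, all limit the reagents that can be used late. The feature exploited here is that H5 and H5'' lie peri to C4=O and C4''=O: each carbonyl oxygen and its peri carbon can hold a metal in a five-membered chelate, and the only other ortho position of each carbonyl is the ring-fusion carbon C8a or C8a''. Both 5-oxygens can therefore be added last, and without O5'' the ring D ketone has one ortho oxygen and ring E one way to close.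

**Retrosynthesis**

14 to 11. The C5–O and C5''–O bonds are cut first. Any other first cut (methyl ethers, pyranone bonds, diaryl ether) leaves a 5''-oxygenated ring D in every precursor and with it the C8''/C6'' question. The precursor 11 is the 5,5''-dideoxy biflavone, whose two benzo rings come from simple ortho-hydroxyacetophenones. The forward reaction must oxygenate two peri C–H bonds among thirteen aryl C–H bonds, must not oxidise the ether-rich rings, and must keep the 4'''-phenol masked; this is done in the flask as trifluoroacetate 12, the oxidation then giving tris(trifluoroacetate) 13.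

11 to 10. The O–benzyl bond on ring F is cut. The 4'''-phenol has to be masked through the enolate and esterification chemistry, where it would otherwise be acylated. Benzyl survives base and brief hot acid and is removed without touching the methyl ethers. The forward hydrogenolysis must leave both pyranone double bonds intact.

10 to 8 (through 9). Ring C is opened at O1–C2 and the C2–C3 bond is cut, leading to diketone 9 and then to aryl ester 8 (Baker–Venkataraman retron). The neighbouring cut, a chalcone closed oxidatively, would need an aldehyde in place of the carboxyl group and an iodine-mediated oxidation on an electron-rich substrate. The ester route arrives at the flavone oxidation level directly and reuses the carboxyl group that activated the ether-forming step. Base-induced acyl transfer must be faster than attack on pyranone E.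

8 to 6 and 7. The ester C–O bond is cut, giving flavone acid 6 and paeonol 7. This is the convergent point: all of ring A arrives as a commercial ketone with a single ortho hydroxyl. A mild esterification of a chelated phenol is required.

6 to 5, and 5 to 3 and 4. Ring E is opened at O1''–C2'' to diketone 5, whose C2''–C3'' bond is cut to ketone 3 and acid chloride 4. Ketone 3 has only one hydroxyl ortho to the acetyl group, so closure can only give the 8''-aryloxy isomer. The tert-butyl ester of 5 is chosen over a methyl ester so that the acid used for ring closure also frees the carboxyl group and no hydroxide meets the flavone.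

3 to 1 and 2. The aryl–oxygen bond on the ring B side of the diaryl ether is cut, giving catechol-type ketone 1 and fluoride 2. Cutting on the ring D side would demand an electrophilic, electron-rich ring D. Forming the ether later, between two flavones, would need a harsher coupling on a larger molecule. Here the ester that will become C2 of ring C activates the fluoride. The forward reaction must choose the unchelated 3-hydroxyl of 1 over the chelated 2-hydroxyl.

**Roads not taken**

Alternative 1: Ring E is cut at C4a''–C4''. A symmetric resorcinol, methyl 4-(2,6-dihydroxy-4-methoxyphenoxy)benzoate A2, adds through either hydroxyl to a ring F propiolate to give the (Z)-3-aryl-3-aryloxyacrylic acid A3. Trifluoroacetic anhydride then closes ring E by Friedel–Crafts acylation at the one free ortho carbon, giving A1. The merit is real: symmetry and a blocked position fix the ether at C8'' with no metal, and the oxygen that becomes O5'' is present from the start. Against it, A2 is not commercial and requires arylation of the central, most hindered oxygen of a protected 5-methoxypyrogallol. The conjugate addition of a di-ortho-substituted phenol needs Z geometry to cyclise. A1 also has the wrong ether pattern (7''-OH, 5''-OMe), so a methylation and a late peri-demethylation follow, and ring C is still to be built. The end game of this road, a Lewis-acid demethylation peri to a carbonyl, is better precedented than a twofold C–H oxidation. The chosen plan sets against it a markedly shorter sequence from commercial ketones with no methyl ether adjustment.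

Alternative 2: Ring A is cut at C4a–C8a. A 4-methoxy-2-pyrone A5 carrying the enone side chain is opened by Mg(OMe)2 in methanol to a diketo ester, whose central methylene attacks the ester carbonyl in a biomimetic Claisen closure to give chalcone A4. The idea is attractive and assembles ring A with its 5,7-pattern without protecting groups. It spends its key step on the ring that poses no regiochemical problem, however. Unit 2 enters A5 fully formed with the ether already at C8'' and a 5''-methyl ether, so the central difficulty is moved to an unspecified earlier stage and a selective 5''-demethylation is added at the end. The enone of A5 is also exposed to methoxide during the ring opening, and A4 still needs oxidative cyclisation to the flavone. The chosen plan is shorter and addresses ring D directly. Alternative 2 has the advantage only in avoiding a late oxidant.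

Alternative 3: Both pyranones are cut at C2=C3 and C2''=C3''. A bis(acylmethylene)triphenylphosphorane A7, with the ring B and ring F carboxyl groups as aryl esters on the ortho oxygens of rings A and D, is heated and closes rings C and E by twofold intramolecular ester Wittig olefination to A6. The closure is neutral, forms both rings in one operation, and BCl3 could then remove the two peri methyl groups and the benzyl group together; that end game is as short as the chosen one and uses better-established chemistry. The cost lies before the key step. Ring D must come from a 2,3-dihydroxy-4,6-dimethoxyacetophenone, which is much less accessible than 1, and two ketones must be brominated and converted to ylides in the presence of electron-rich rings and aryl esters. Stabilised ylides also attack ester carbonyls only at high temperature. The chosen plan uses simpler starting materials and fewer steps, and accepts in exchange the risk of one late oxidation.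

Key step: step 7

Remark on the chemistry: the two new phenol oxygens are taken to arrive as trifluoroacetate, so the species leaving the catalytic cycle are aryl trifluoroacetates, which methanol cleaves in the work-up of the same step.

**Route**

Step 1
Reactants: 1 1-(2,3-dihydroxy-4-methoxyphenyl)ethan-1-one (2',3'-dihydroxy-4'-methoxyacetophenone); 2 tert-butyl 4-fluorobenzoate
Product: 3 tert-butyl 4-(3-acetyl-2-hydroxy-6-methoxyphenoxy)benzoate
Conditions: K2CO3 (2.5 equiv), DMSO, 120 °C, N2
Reagents that add atoms: none
Why: Nucleophilic aromatic substitution on a para-ester-activated aryl fluoride; the 2-hydroxyl is hydrogen-bonded to the acetyl group and its phenoxide is delocalised into it, so the unchelated 3-phenoxide should be arylated, and the tert-butyl ester resists phenoxide at both its acyl and alkyl carbon.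

Step 2
Reactants: 3 tert-butyl 4-(3-acetyl-2-hydroxy-6-methoxyphenoxy)benzoate; 4 4-(benzyloxy)benzoyl chloride
Product: 5 tert-butyl 4-(3-{3-[4-(benzyloxy)phenyl]-3-oxopropanoyl}-2-hydroxy-6-methoxyphenoxy)benzoate
Conditions: LiHMDS (3.2 equiv), THF, −78 °C; add 4, −78 °C → rt; 1 M HCl
Reagents that add atoms: none
Why: Acylation of the lithium phenoxide–enolate dianion of an ortho-hydroxyacetophenone by an aroyl chloride, the one-flask form of the Baker–Venkataraman diketone synthesis; the third equivalent of base takes up the acidic diketone, and the hindered tert-butyl ester without α-hydrogen is inert at low temperature.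

Step 3
Reactants: 5 tert-butyl 4-(3-{3-[4-(benzyloxy)phenyl]-3-oxopropanoyl}-2-hydroxy-6-methoxyphenoxy)benzoate
Product: 6 4-({2-[4-(benzyloxy)phenyl]-7-methoxy-4-oxo-4H-chromen-8-yl}oxy)benzoic acid
Conditions: AcOH, cat. H2SO4, 90 °C
Reagents that add atoms: none
Why: Acid-catalysed cyclodehydration of a 2-hydroxyaryl 1,3-diketone to the flavone (6-exo-trig addition of the phenol to the protonated carbonyl, then loss of water) with concurrent acidolysis of the tert-butyl ester; ring E can close only through the single ortho oxygen, which places the aryloxy group at C8''.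

Step 4
Reactants: 6 4-({2-[4-(benzyloxy)phenyl]-7-methoxy-4-oxo-4H-chromen-8-yl}oxy)benzoic acid; 7 1-(2-hydroxy-4-methoxyphenyl)ethan-1-one (paeonol)
Product: 8 2-acetyl-5-methoxyphenyl 4-({2-[4-(benzyloxy)phenyl]-7-methoxy-4-oxo-4H-chromen-8-yl}oxy)benzoate
Conditions: DCC, DMAP (cat.), CH2Cl2/DMF, rt
Reagents that add atoms: none
Why: Steglich esterification; the O-acylisourea of 6 is relayed through the acylpyridinium ion to the chelated phenol of paeonol, the only nucleophile present.

Step 5
Reactants: 8 2-acetyl-5-methoxyphenyl 4-({2-[4-(benzyloxy)phenyl]-7-methoxy-4-oxo-4H-chromen-8-yl}oxy)benzoate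
Product: 10 2-[4-(benzyloxy)phenyl]-7-methoxy-8-[4-(7-methoxy-4-oxo-4H-chromen-2-yl)phenoxy]-4H-chromen-4-one, via 1,3-diketone 9 (not isolated)
Conditions: KOtBu (3 equiv), THF, 0 °C → rt; AcOH, concentrate; then AcOH, cat. H2SO4, 90 °C
Reagents that add atoms: none
Why: Baker–Venkataraman rearrangement (intramolecular acyl transfer from the aryl ester to the ketone enolate through a six-membered transition state) followed by acid cyclodehydration of the crude diketone, the classical flavone synthesis; ring E has no acidic C–H to compete with the acetyl group for the base.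

Step 6
Reactants: 10 2-[4-(benzyloxy)phenyl]-7-methoxy-8-[4-(7-methoxy-4-oxo-4H-chromen-2-yl)phenoxy]-4H-chromen-4-one
Product: 11 2-(4-hydroxyphenyl)-7-methoxy-8-[4-(7-methoxy-4-oxo-4H-chromen-2-yl)phenoxy]-4H-chromen-4-one
Conditions: H2 (1 atm), 10% Pd/C, THF/MeOH, rt
Reagents that add atoms: none
Why: Hydrogenolysis of an aryl benzyl ether over palladium at atmospheric pressure; the cross-conjugated pyranone double bonds, the methyl ethers and the diaryl ether should not be reduced under these conditions.

Step 7
Reactants: 11 2-(4-hydroxyphenyl)-7-methoxy-8-[4-(7-methoxy-4-oxo-4H-chromen-2-yl)phenoxy]-4H-chromen-4-one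
Product: 14 5-hydroxy-2-(4-hydroxyphenyl)-8-[4-(5-hydroxy-7-methoxy-4-oxo-4H-chromen-2-yl)phenoxy]-7-methoxy-4H-chromen-4-one (CNP0415865.0), via aryl trifluoroacetate 12 (not isolated), via tris(trifluoroacetate) 13 (not isolated)
Conditions: TFA/TFAA (3:1), rt, 30 min; then [RuCl2(p-cymene)]2 (10 mol %), PhI(OCOCF3)2 (3 equiv), 80 °C; concentrate; MeOH, NaHCO3, rt
Reagents that add atoms: PhI(OCOCF3)2, O=C(OI(OC(=O)C(F)(F)F)c1ccccc1)C(F)(F)F; trifluoroacetic acid, OC(=O)C(F)(F)F (the two new phenol oxygens come from trifluoroacetate, which exchanges between the iodine reagent and the medium)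
Why: Trifluoroacetic anhydride first converts the 4'''-phenol into trifluoroacetate 12, so that no free phenol meets the trivalent iodine oxidant. The divalent ruthenium trifluoroacetate formed from [RuCl2(p-cymene)]2 binds the C4=O or C4''=O oxygen and cleaves the peri C5–H or C5''–H bond by concerted metalation–deprotonation, giving a five-membered ruthenacycle. PhI(OCOCF3)2 oxidises this to a tetravalent ruthenium trifluoroacetate, and C–O reductive elimination releases the aryl trifluoroacetate and returns divalent ruthenium; one turnover at each flavone unit gives 13, and methanol buffered with NaHCO3 then cleaves all three trifluoroacetates to 14. The closest known reaction type is the ketone-directed ortho C–H hydroxylation of aryl ketones, xanthones and flavones with this catalyst and oxidant, used here twice in one molecule. The step closes no ring and creates no stereocentre; it forms the C5–O and C5''–O bonds. It needs site selectivity for C5 and C5'' over eleven other aryl C–H bonds and the two C3–H bonds, and geometry secures it: the second ortho position of each carbonyl is the ring-fusion carbon C8a or C8a'', and C3–H would require a four-membered metallacycle. Over-oxidation is checked because each new oxygen leaves the cycle as an electron-poor trifluoroacetate and because protonation of the pyranones in trifluoroacetic acid lowers the electron density of rings A, B, D and F toward the iodine reagent.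

**Compound list**

1 | 1-(2,3-dihydroxy-4-methoxyphenyl)ethan-1-one (2',3'-dihydroxy-4'-methoxyacetophenone) | CC(=O)c1ccc(OC)c(O)c1O | starting material
2 | tert-butyl 4-fluorobenzoate | CC(C)(C)OC(=O)c1ccc(F)cc1 | starting material
3 | tert-butyl 4-(3-acetyl-2-hydroxy-6-methoxyphenoxy)benzoate | CC(=O)c1ccc(OC)c(Oc2ccc(C(=O)OC(C)(C)C)cc2)c1O | intermediate
4 | 4-(benzyloxy)benzoyl chloride | O=C(Cl)c1ccc(OCc2ccccc2)cc1 | starting material
5 | tert-butyl 4-(3-{3-[4-(benzyloxy)phenyl]-3-oxopropanoyl}-2-hydroxy-6-methoxyphenoxy)benzoate | CC(C)(C)OC(=O)c1ccc(Oc2c(OC)ccc(C(=O)CC(=O)c3ccc(OCc4ccccc4)cc3)c2O)cc1 | intermediate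
6 | 4-({2-[4-(benzyloxy)phenyl]-7-methoxy-4-oxo-4H-chromen-8-yl}oxy)benzoic acid | O=C(O)c1ccc(Oc2c(OC)ccc3c(=O)cc(-c4ccc(OCc5ccccc5)cc4)oc23)cc1 | intermediate
7 | 1-(2-hydroxy-4-methoxyphenyl)ethan-1-one (paeonol) | CC(=O)c1ccc(OC)cc1O | starting material
8 | 2-acetyl-5-methoxyphenyl 4-({2-[4-(benzyloxy)phenyl]-7-methoxy-4-oxo-4H-chromen-8-yl}oxy)benzoate | CC(=O)c1ccc(OC)cc1OC(=O)c1ccc(Oc2c(OC)ccc3c(=O)cc(-c4ccc(OCc5ccccc5)cc4)oc23)cc1 | intermediate
9 | 1-[4-({2-[4-(benzyloxy)phenyl]-7-methoxy-4-oxo-4H-chromen-8-yl}oxy)phenyl]-3-(2-hydroxy-4-methoxyphenyl)propane-1,3-dione | COc1ccc(C(=O)CC(=O)c2ccc(Oc3c(OC)ccc4c(=O)cc(-c5ccc(OCc6ccccc6)cc5)oc34)cc2)c(O)c1 | intermediate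
10 | 2-[4-(benzyloxy)phenyl]-7-methoxy-8-[4-(7-methoxy-4-oxo-4H-chromen-2-yl)phenoxy]-4H-chromen-4-one | COc1ccc2c(=O)cc(-c3ccc(Oc4c(OC)ccc5c(=O)cc(-c6ccc(OCc7ccccc7)cc6)oc45)cc3)oc2c1 | intermediate
11 | 2-(4-hydroxyphenyl)-7-methoxy-8-[4-(7-methoxy-4-oxo-4H-chromen-2-yl)phenoxy]-4H-chromen-4-one | COc1ccc2c(=O)cc(-c3ccc(Oc4c(OC)ccc5c(=O)cc(-c6ccc(O)cc6)oc45)cc3)oc2c1 | intermediate
12 | 4-{7-methoxy-8-[4-(7-methoxy-4-oxo-4H-chromen-2-yl)phenoxy]-4-oxo-4H-chromen-2-yl}phenyl trifluoroacetate | COc1ccc2c(=O)cc(-c3ccc(Oc4c(OC)ccc5c(=O)cc(-c6ccc(OC(=O)C(F)(F)F)cc6)oc45)cc3)oc2c1 | intermediate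
13 | 5,5'',4'''-tris-O-(trifluoroacetyl) derivative of 14 | COc1cc(OC(=O)C(F)(F)F)c2c(=O)cc(-c3ccc(Oc4c(OC)cc(OC(=O)C(F)(F)F)c5c(=O)cc(-c6ccc(OC(=O)C(F)(F)F)cc6)oc45)cc3)oc2c1 | intermediate
14 | 5-hydroxy-2-(4-hydroxyphenyl)-8-[4-(5-hydroxy-7-methoxy-4-oxo-4H-chromen-2-yl)phenoxy]-7-methoxy-4H-chromen-4-one (CNP0415865.0) | COc1cc(O)c2c(=O)cc(-c3ccc(Oc4c(OC)cc(O)c5c(=O)cc(-c6ccc(O)cc6)oc45)cc3)oc2c1 | target

**Step count and risks**

Total step count: 7. Longest linear sequence: 7 steps (1 to 14), with 2, 4 and 7 added along the way.

Step 7 (key step). The trivalent iodine reagent may oxidise the ether-bearing rings without direction (ring trifluoroacetoxylation or oxidative coupling), or the second hydroxylation may stall after the first, leaving mixtures of mono- and bis-oxygenated material. Fallback: separate C–H cleavage from oxidation. Starting from 10, carbonyl-directed ortho C–H borylation of the two aryl ketone units ([Ir(OMe)(cod)]2, AsPh3, B2pin2, about 120 °C, a reaction known for aryl ketones) would give the 5,5''-bis(pinacolboronate) F1. Oxidation with NaBO3·4H2O in THF/water would give the 4'''-O-benzyl ether of the target F2. Hydrogenolysis as in step 6 would then return to the route at 14.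

Step 1. Substitution may be slow, because the phenoxide is flanked on both sides and the fluoride is only ester-activated; at the temperature needed, arylation at the chelated oxygen or air oxidation of the catechol dianion may compete. Fallback: make the ether after ring E is closed, with a stronger electrophile. From 1, dianion acylation with 4 (LiHMDS, 4.2 equiv) would give 1-[4-(benzyloxy)phenyl]-3-(2,3-dihydroxy-4-methoxyphenyl)propane-1,3-dione F3. Acid cyclodehydration would give 2-[4-(benzyloxy)phenyl]-8-hydroxy-7-methoxy-4H-chromen-4-one F4, which has a single free hydroxyl. Substitution on 4-fluorobenzaldehyde (K2CO3, DMF, 100 °C) would give 4-({2-[4-(benzyloxy)phenyl]-7-methoxy-4-oxo-4H-chromen-8-yl}oxy)benzaldehyde F5. Pinnick oxidation (NaClO2, NaH2PO4, 2-methyl-2-butene) would return to the route at 6.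

Step 2. Acylation may stop at the hindered phenoxide oxygen without acyl transfer to carbon, or a second acyl group may be taken up. Fallback: the two-stage sequence. From 3, acylation of the phenol with 4 (K2CO3, acetone) would give tert-butyl 4-(3-acetyl-2-{[4-(benzyloxy)benzoyl]oxy}-6-methoxyphenoxy)benzoate F6. Baker–Venkataraman rearrangement (KOH, pyridine, 50 °C) would return to the route at 5.

Step 5. tert-Butoxide or the enolate may add to C2'' of pyranone E and open it, or the aryl ester may be cleaved intermolecularly before acyl transfer. Partial loss of the benzyl group in the hot acid is harmless, because it leads to 11. Fallback: form the C2–C3 bond intermolecularly at low temperature. From 6, oxalyl chloride with catalytic DMF would give 4-({2-[4-(benzyloxy)phenyl]-7-methoxy-4-oxo-4H-chromen-8-yl}oxy)benzoyl chloride F7. Addition of F7 to the dilithium phenoxide–enolate of 7 (LiHMDS, THF, −78 °C) would return to the route at 9, which is cyclised as in step 5.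

Step 6. Over-reduction of the C2=C3 or C2''=C3'' bond, or stalling because the biflavone is poorly soluble, may occur. Fallback: non-reductive debenzylation of 10 with BCl3 and pentamethylbenzene as cation scavenger (CH2Cl2, −78 °C), which returns to the route at 11 without a new compound.

**Further compounds**

F1 | step 7 | 2-[4-(benzyloxy)phenyl]-7-methoxy-8-{4-[7-methoxy-4-oxo-5-(4,4,5,5-tetramethyl-1,3,2-dioxaborolan-2-yl)-4H-chromen-2-yl]phenoxy}-5-(4,4,5,5-tetramethyl-1,3,2-dioxaborolan-2-yl)-4H-chromen-4-one | COc1cc(B9OC(C)(C)C(C)(C)O9)c2c(=O)cc(-c3ccc(Oc4c(OC)cc(B8OC(C)(C)C(C)(C)O8)c5c(=O)cc(-c6ccc(OCc7ccccc7)cc6)oc45)cc3)oc2c1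
F2 | step 7 | 2-[4-(benzyloxy)phenyl]-5-hydroxy-8-[4-(5-hydroxy-7-methoxy-4-oxo-4H-chromen-2-yl)phenoxy]-7-methoxy-4H-chromen-4-one | COc1cc(O)c2c(=O)cc(-c3ccc(Oc4c(OC)cc(O)c5c(=O)cc(-c6ccc(OCc7ccccc7)cc6)oc45)cc3)oc2c1
F3 | step 1 | 1-[4-(benzyloxy)phenyl]-3-(2,3-dihydroxy-4-methoxyphenyl)propane-1,3-dione | COc1ccc(C(=O)CC(=O)c2ccc(OCc3ccccc3)cc2)c(O)c1O
F4 | step 1 | 2-[4-(benzyloxy)phenyl]-8-hydroxy-7-methoxy-4H-chromen-4-one | COc1ccc2c(=O)cc(-c3ccc(OCc4ccccc4)cc3)oc2c1O
F5 | step 1 | 4-({2-[4-(benzyloxy)phenyl]-7-methoxy-4-oxo-4H-chromen-8-yl}oxy)benzaldehyde | O=Cc1ccc(Oc2c(OC)ccc3c(=O)cc(-c4ccc(OCc5ccccc5)cc4)oc23)cc1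
F6 | step 2 | tert-butyl 4-(3-acetyl-2-{[4-(benzyloxy)benzoyl]oxy}-6-methoxyphenoxy)benzoate | CC(=O)c1ccc(OC)c(Oc2ccc(C(=O)OC(C)(C)C)cc2)c1OC(=O)c1ccc(OCc2ccccc2)cc1
F7 | step 5 | 4-({2-[4-(benzyloxy)phenyl]-7-methoxy-4-oxo-4H-chromen-8-yl}oxy)benzoyl chloride | O=C(Cl)c1ccc(Oc2c(OC)ccc3c(=O)cc(-c4ccc(OCc5ccccc5)cc4)oc23)cc1
F0 | step 6 | none | none
A1 | alternative 1 | methyl 4-({2-[4-(benzyloxy)phenyl]-7-hydroxy-5-methoxy-4-oxo-4H-chromen-8-yl}oxy)benzoate | COC(=O)c1ccc(Oc2c(O)cc(OC)c3c(=O)cc(-c4ccc(OCc5ccccc5)cc4)oc23)cc1
A2 | alternative 1 | methyl 4-(2,6-dihydroxy-4-methoxyphenoxy)benzoate | COC(=O)c1ccc(Oc2c(O)cc(OC)cc2O)cc1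
A3 | alternative 1 | (Z)-3-[4-(benzyloxy)phenyl]-3-{3-hydroxy-5-methoxy-2-[4-(methoxycarbonyl)phenoxy]phenoxy}prop-2-enoic acid | COC(=O)c1ccc(Oc2c(O)cc(OC)cc2O/C(=C\C(=O)O)c2ccc(OCc3ccccc3)cc2)cc1
A4 | alternative 2 | (E)-3-[4-({2-[4-(benzyloxy)phenyl]-5,7-dimethoxy-4-oxo-4H-chromen-8-yl}oxy)phenyl]-1-(2,6-dihydroxy-4-methoxyphenyl)prop-2-en-1-one | COc1cc(O)c(C(=O)/C=C/c2ccc(Oc3c(OC)cc(OC)c4c(=O)cc(-c5ccc(OCc6ccccc6)cc5)oc34)cc2)c(O)c1
A5 | alternative 2 | 6-{(E)-4-[4-({2-[4-(benzyloxy)phenyl]-5,7-dimethoxy-4-oxo-4H-chromen-8-yl}oxy)phenyl]-2-oxobut-3-en-1-yl}-4-methoxy-2H-pyran-2-one | COc1cc(CC(=O)/C=C/c2ccc(Oc3c(OC)cc(OC)c4c(=O)cc(-c5ccc(OCc6ccccc6)cc5)oc34)cc2)oc(=O)c1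
A6 | alternative 3 | 2-[4-(benzyloxy)phenyl]-8-[4-(5,7-dimethoxy-4-oxo-4H-chromen-2-yl)phenoxy]-5,7-dimethoxy-4H-chromen-4-one | COc1cc(OC)c2c(=O)cc(-c3ccc(Oc4c(OC)cc(OC)c5c(=O)cc(-c6ccc(OCc7ccccc7)cc6)oc45)cc3)oc2c1
A7 | alternative 3 | 3,5-dimethoxy-2-[(triphenyl-λ5-phosphanylidene)acetyl]phenyl 4-{2-{[4-(benzyloxy)benzoyl]oxy}-4,6-dimethoxy-3-[(triphenyl-λ5-phosphanylidene)acetyl]phenoxy}benzoate | COc1cc(OC)c(C(=O)C=P(c2ccccc2)(c2ccccc2)c2ccccc2)c(OC(=O)c2ccc(Oc3c(OC)cc(OC)c(C(=O)C=P(c4ccccc4)(c4ccccc4)c4ccccc4)c3OC(=O)c3ccc(OCc4ccccc4)cc3)cc2)c1
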